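**Retrosynthetic overview**

1. The target is read as three rings joined by two CH2 bridges: ring A (a 2-butanoyl-4,4-dimethylcyclohexane-1,3,5-trione enol: C1 carbonyl, C2 bearing butanoyl, C3, C4 = C(CH3)2, C5, C6 bearing the bridge), ring B (butanoylphloroglucinol) and ring C (aspidinol). Rings B and C enter as intact arenes and are never closed in the route.
2. Last disconnection (three components, one flask): the bonds C1–C2 of ring A, C6–CH2 and CH2–ring B are cut. This gives the B–C diarylmethane, a one-carbon iminium salt and an enol δ-lactone that is a constitutional isomer of butanoylfilicinic acid, with the lactone oxygen standing where C2 of ring A will bond to C1.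
3. Enabling feature: every bond of ring A joins a carbonyl carbon to an α-carbon and C4 is quaternary. The ring therefore cannot aromatize, the C3 carbonyl can enolize only toward C2, and the C1–C2 bond can be stored as the acyl–O bond of an enol lactone whose C3 (future C6 of ring A, between the carbonyls that become C1 and C5) is its one soft nucleophilic carbon. The ring-B carbon flanked by two hydroxyls supplies the ortho-quinone methide.
4. The B–C bridge is made earlier by the same Mannich/quinone-methide logic from aspidinol (from 2-methylphloroglucinol by C-acylation and para-O-methylation) and butanoylphloroglucinol. The lactone comes from methyl 2,2-dimethylacetoacetate by two Claisen acylations and an acid-mediated enol lactonization.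
5. Ring order: rings B and C pre-formed; temporary lactone ring (step 7); ring A last (step 8), by lactone-to-carbocycle acyl transfer in the same operation that builds the A–B bridge.

Key step: step 8

Assumption: 1-(2,4,6-trihydroxyphenyl)butan-1-one, methyl 2,2-dimethyl-3-oxobutanoate, N-methoxy-N-methylbutanamide and tert-butyl acetate are taken as catalogue compounds, and each enolizable β-di- or β-tricarbonyl unit is drawn in one tautomeric form although the tautomers equilibrate.

**Route**

Step 1
Reactants: 1 2-methylbenzene-1,3,5-triol (2,4,6-trihydroxytoluene); 2 butanoyl chloride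
Product: 3 1-(2,4,6-trihydroxy-3-methylphenyl)butan-1-one
Conditions: AlCl3 (3 equiv), PhNO2, 60 °C; then cold 1 M HCl
Reagents that add atoms: none
Why: Friedel–Crafts acylation at one of the two equivalent free ring carbons of the electron-rich triol should stop at the monoketone, because the first acyl group deactivates the ring toward a second acylation.

Step 2
Reactants: 3 1-(2,4,6-trihydroxy-3-methylphenyl)butan-1-one
Product: 4 1-(2,6-dihydroxy-4-methoxy-3-methylphenyl)butan-1-one (aspidinol)
Conditions: Me2SO4 (1.0 equiv), K2CO3 (1.0 equiv), acetone, 23 °C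
Reagents that add atoms: dimethyl sulfate, COS(=O)(=O)OC
Why: Williamson-type O-methylation with one equivalent of electrophile should take the 4-OH para to the ketone, which is the most acidic hydroxyl and the only one that does not flank the chelating carbonyl.

Step 3
Reactants: 4 1-(2,6-dihydroxy-4-methoxy-3-methylphenyl)butan-1-one
Product: 5 1-[3-[(dimethylamino)methyl]-2,6-dihydroxy-4-methoxy-5-methylphenyl]butan-1-one
Conditions: 37% aq. CH2O, 40% aq. Me2NH, EtOH, 23 °C
Reagents that add atoms: formaldehyde, C=O; dimethylamine, CNC
Why: Mannich aminomethylation can only occur at the single unsubstituted aromatic carbon of 4, so the regiochemistry is fixed by the substrate.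

Step 4
Reactants: 5 1-[3-[(dimethylamino)methyl]-2,6-dihydroxy-4-methoxy-5-methylphenyl]butan-1-one; 6 1-(2,4,6-trihydroxyphenyl)butan-1-one
Product: 7 1-[3-[(3-butanoyl-2,4-dihydroxy-6-methoxy-5-methylphenyl)methyl]-2,4,6-trihydroxyphenyl]butan-1-one
Conditions: 6 (3 equiv), 1,4-dioxane, 100 °C, slow N2 purge
Reagents that add atoms: none
Why: Thermal retro-Mannich loss of dimethylamine should give an ortho-quinone methide that is trapped by C-alkylation (Friedel–Crafts-type conjugate addition) at one of the two equivalent free carbons of 6, the excess of 6 suppressing double alkylation.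

Step 5
Reactants: 8 methyl 2,2-dimethyl-3-oxobutanoate; 9 N-methoxy-N-methylbutanamide
Product: 10 methyl 2,2-dimethyl-3,5-dioxooctanoate
Conditions: LiN(SiMe3)2 (2.1 equiv), THF, −78 °C; then 9, −78 to 0 °C; then 1 M HCl
Reagents that add atoms: none
Why: Crossed Claisen-type C-acylation of the lithium enolate of the methyl ketone (the only enolizable position, since C2 is quaternary) with an N-methoxy-N-methylamide should stop at the 1,3-diketone because the chelated tetrahedral adduct survives until work-up.

Step 6
Reactants: 10 methyl 2,2-dimethyl-3,5-dioxooctanoate; 11 tert-butyl acetate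
Product: 12 tert-butyl 4,4-dimethyl-3,5,7-trioxodecanoate
Conditions: LiN(iPr)2 (3.5 equiv), 11 (3.5 equiv), THF, −78 °C; then 10, −78 to 0 °C; then cold 1 M HCl
Reagents that add atoms: none
Why: Claisen condensation of excess lithium tert-butyl acetate enolate with the methyl ester should proceed because the first equivalent protects the 1,3-diketone as its enolate and deprotonation of the new β-keto ester drives the equilibrium.

Step 7
Reactants: 12 tert-butyl 4,4-dimethyl-3,5,7-trioxodecanoate
Product: 14 (6Z)-4-hydroxy-5,5-dimethyl-6-(2-oxopentylidene)-5,6-dihydro-2H-pyran-2-one, via triketo acid 13 (not isolated)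
Conditions: CF3CO2H, (CF3CO)2O (2 equiv), CH2Cl2, 0 to 23 °C
Reagents that add atoms: none
Why: Acidolysis of the tert-butyl ester and mixed-anhydride activation should let the enol oxygen of the 5,7-diketone acylate in a 6-exo-trig enol lactonization (the known route from 3,5-dioxo esters to 4-hydroxypyran-2-ones) before the β-keto acid can decarboxylate; because C4 is quaternary the C5 carbonyl can enolize only toward C6, which fixes the exocyclic (Z)-alkylidene lactone, with butanoyl cis to the ring oxygen as in the chelated enol and away from the gem-dimethyl group.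

Step 8
Reactants: 7 1-[3-[(3-butanoyl-2,4-dihydroxy-6-methoxy-5-methylphenyl)methyl]-2,4,6-trihydroxyphenyl]butan-1-one; 14 (6Z)-4-hydroxy-5,5-dimethyl-6-(2-oxopentylidene)-5,6-dihydro-2H-pyran-2-one
Product: 19 2-butanoyl-6-[[3-butanoyl-5-[(3-butanoyl-2,4-dihydroxy-6-methoxy-5-methylphenyl)methyl]-2,4,6-trihydroxyphenyl]methyl]-3,5-dihydroxy-4,4-dimethylcyclohexa-2,5-dien-1-one, via Mannich base 15 (not isolated), via ortho-quinone methide 16 (not isolated), via bridged enol lactone 17 (not isolated), via seco methyl ester 18 (not isolated)
Conditions: [CH2=NMe2]I (1.05 equiv), MeCN, 23 °C; then 14, Et3N, 50 °C; then Mg(OMe)2 (6 equiv), MeOH, 60 °C; then cold 1 M HCl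
Reagents that add atoms: N,N-dimethylmethyleneiminium iodide, C=[N+](C)C.[I-]
Why: Mannich aminomethylation of the only free aromatic carbon of ring B gives 15, loss of Me2NH gives ortho-quinone methide 16, and the enolate of 14 adds through its C3 (Michael addition) to give 17; methoxide then opens the enol lactone (directly or by E1cB expulsion of the diketonate through an acylketene) to 18, whose freed magnesium β-diketonate carbon attacks the ester carbonyl and forms the C1–C2 bond of ring A with loss of methanol. The closest known reaction types are the Mannich-base/quinone-methide union of acylphloroglucinols with filicinic acids and the Mg(OMe)2-mediated Claisen conversion of 6-(2-oxoalkyl)-4-hydroxypyran-2-ones into acylphloroglucinols. Ring A closes in a 6-(enolexo)-exo-trig Dieckmann-type C-acylation, and no stereocentre is formed because the stereocentre of 18 and the alkene geometry of 14 disappear on enolization. The step needs one C-alkylation at each partner and C- over O-acylation: 7 has a single free ring carbon, the lactone has a single soft carbon because the future C2 of ring A is masked as the vinylogous-ester CH and C5 is quaternary, and O-alkylation or O-acylation (including aryl lactone formation with a ring B hydroxyl) is reversible whereas the C-acylated triketone leaves the equilibria as its chelated enolate. Capture of 16 by the intact lactone is staged before Mg(OMe)2 is added, and should some lactone rearrange first the resulting acylfilicinate is alkylated at the same carbon, so both orders converge on 19.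

**Compound list**

1 | 2-methylbenzene-1,3,5-triol (2,4,6-trihydroxytoluene) | Cc1c(O)cc(O)cc1O | starting material
2 | butanoyl chloride | CCCC(=O)Cl | starting material
3 | 1-(2,4,6-trihydroxy-3-methylphenyl)butan-1-one | CCCC(=O)c1c(O)cc(O)c(C)c1O | intermediate
4 | 1-(2,6-dihydroxy-4-methoxy-3-methylphenyl)butan-1-one (aspidinol) | CCCC(=O)c1c(O)cc(OC)c(C)c1O | intermediate
5 | 1-[3-[(dimethylamino)methyl]-2,6-dihydroxy-4-methoxy-5-methylphenyl]butan-1-one | CCCC(=O)c1c(O)c(CN(C)C)c(OC)c(C)c1O | intermediate
6 | 1-(2,4,6-trihydroxyphenyl)butan-1-one | CCCC(=O)c1c(O)cc(O)cc1O | starting material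
7 | 1-[3-[(3-butanoyl-2,4-dihydroxy-6-methoxy-5-methylphenyl)methyl]-2,4,6-trihydroxyphenyl]butan-1-one | CCCC(=O)c1c(O)cc(O)c(Cc2c(O)c(C(=O)CCC)c(O)c(C)c2OC)c1O | intermediate
8 | methyl 2,2-dimethyl-3-oxobutanoate | CC(=O)C(C)(C)C(=O)OC | starting material
9 | N-methoxy-N-methylbutanamide | CCCC(=O)N(C)OC | starting material
10 | methyl 2,2-dimethyl-3,5-dioxooctanoate | CCCC(=O)CC(=O)C(C)(C)C(=O)OC | intermediate
11 | tert-butyl acetate | CC(=O)OC(C)(C)C | starting material
12 | tert-butyl 4,4-dimethyl-3,5,7-trioxodecanoate | CCCC(=O)CC(=O)C(C)(C)C(=O)CC(=O)OC(C)(C)C | intermediate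
13 | 4,4-dimethyl-3,5,7-trioxodecanoic acid (not isolated) | CCCC(=O)CC(=O)C(C)(C)C(=O)CC(=O)O | intermediate
14 | (6Z)-4-hydroxy-5,5-dimethyl-6-(2-oxopentylidene)-5,6-dihydro-2H-pyran-2-one | CCCC(=O)/C=C1\OC(=O)C=C(O)C1(C)C | intermediate
15 | 1-[3-[(3-butanoyl-2,4-dihydroxy-6-methoxy-5-methylphenyl)methyl]-5-[(dimethylamino)methyl]-2,4,6-trihydroxyphenyl]butan-1-one (not isolated in step 8) | CCCC(=O)c1c(O)c(CN(C)C)c(O)c(Cc2c(O)c(C(=O)CCC)c(O)c(C)c2OC)c1O | intermediate
16 | 2-butanoyl-4-[(3-butanoyl-2,4-dihydroxy-6-methoxy-5-methylphenyl)methyl]-3,5-dihydroxy-6-methylidenecyclohexa-2,4-dien-1-one (not isolated) | C=C1C(=O)C(C(=O)CCC)=C(O)C(Cc2c(O)c(C(=O)CCC)c(O)c(C)c2OC)=C1O | intermediate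
17 | (6Z)-3-[[3-butanoyl-5-[(3-butanoyl-2,4-dihydroxy-6-methoxy-5-methylphenyl)methyl]-2,4,6-trihydroxyphenyl]methyl]-4-hydroxy-5,5-dimethyl-6-(2-oxopentylidene)-5,6-dihydro-2H-pyran-2-one (not isolated) | CCCC(=O)/C=C1\OC(=O)C(Cc2c(O)c(Cc3c(O)c(C(=O)CCC)c(O)c(C)c3OC)c(O)c(C(=O)CCC)c2O)=C(O)C1(C)C | intermediate
18 | methyl 2-[[3-butanoyl-5-[(3-butanoyl-2,4-dihydroxy-6-methoxy-5-methylphenyl)methyl]-2,4,6-trihydroxyphenyl]methyl]-4,4-dimethyl-3,5,7-trioxodecanoate (racemic at C2, not isolated) | CCCC(=O)CC(=O)C(C)(C)C(=O)C(Cc1c(O)c(Cc2c(O)c(C(=O)CCC)c(O)c(C)c2OC)c(O)c(C(=O)CCC)c1O)C(=O)OC | intermediate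
19 | 2-butanoyl-6-[[3-butanoyl-5-[(3-butanoyl-2,4-dihydroxy-6-methoxy-5-methylphenyl)methyl]-2,4,6-trihydroxyphenyl]methyl]-3,5-dihydroxy-4,4-dimethylcyclohexa-2,5-dien-1-one (no stereocentre) | CCCC(=O)C1=C(O)C(C)(C)C(O)=C(Cc2c(O)c(Cc3c(O)c(C(=O)CCC)c(O)c(C)c3OC)c(O)c(C(=O)CCC)c2O)C1=O | target

**Step count and risks**

Total step count: 8. Longest linear sequence: 5 steps (steps 1, 2, 3, 4 and 8); the lactone branch (steps 5, 6, 7) joins at step 8.

The three steps most likely to fail:

Step 8 (key step). What may go wrong: premature opening of the lactone followed by alkylation of the acyclic triketo ester at the wrong methylene, sluggish acyl transfer, or base-induced scrambling of the two methylene bridges (retro-Friedel–Crafts exchange) during the warm alkoxide stage. Fallback: ring closure and bridging are separated. Setting out from 14, brief treatment with NaOMe in MeOH at 23 °C should isomerize the lactone by the same Claisen closure to 2-butanoyl-3,5-dihydroxy-4,4-dimethylcyclohexa-2,5-dien-1-one F1, whose C6 is its only nucleophilic carbon. Compound 7 is aminomethylated as in the first stage of step 8 and the Mannich base 15 is isolated. F1 and 15 are then heated in 1,4-dioxane at 90 °C without added base, the classical union of a filicinic acid with a phenolic Mannich base through the ortho-quinone methide, which comes back to the route at 19.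

Step 7. What may go wrong: decarboxylation of the β-keto acid 13 before it lactonizes, or C- in place of O-acylation under the strongly acidic activation. Fallback: setting out from 12, slow addition to toluene at 105 °C should expel tert-butanol by retro-ene fragmentation of the tert-butyl β-keto ester and give the acylketene 4,4-dimethyl-3,5,7-trioxodec-1-en-1-one F2 (not isolated), which is trapped intramolecularly by the enol oxygen of the 5,7-diketone. This neutral acylketene lactonization never passes through a free carboxylic acid and comes back to the route at 14.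

Step 6. What may go wrong: slow addition of the ester enolate to the hindered α-quaternary methyl ester, with retro-Claisen fragmentation or self-condensation of the enolate taking over. Fallback: setting out from 10, saponification (LiOH, THF/H2O) should give 2,2-dimethyl-3,5-dioxooctanoic acid F3, and activation with 1,1'-carbonyldiimidazole should give 1-(imidazol-1-yl)-2,2-dimethyloctane-1,3,5-trione F4. Decarboxylative Claisen condensation of F4 with Mg(O2CCH2CO2tBu)2 in THF passes through 2-(tert-butoxycarbonyl)-4,4-dimethyl-3,5,7-trioxodecanoic acid F5 (not isolated), which loses CO2 on acidic work-up, and comes back to the route at 12.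

**Further compounds**

F1 | step 8 | 2-butanoyl-3,5-dihydroxy-4,4-dimethylcyclohexa-2,5-dien-1-one (butanoylfilicinic acid) | CCCC(=O)C1=C(O)C(C)(C)C(O)=CC1=O
F2 | step 7 | 4,4-dimethyl-3,5,7-trioxodec-1-en-1-one (acylketene, not isolated) | CCCC(=O)CC(=O)C(C)(C)C(=O)C=C=O
F3 | step 6 | 2,2-dimethyl-3,5-dioxooctanoic acid | CCCC(=O)CC(=O)C(C)(C)C(=O)O
F4 | step 6 | 1-(imidazol-1-yl)-2,2-dimethyloctane-1,3,5-trione | CCCC(=O)CC(=O)C(C)(C)C(=O)n1ccnc1
F5 | step 6 | 2-(tert-butoxycarbonyl)-4,4-dimethyl-3,5,7-trioxodecanoic acid (racemic, not isolated) | CCCC(=O)CC(=O)C(C)(C)C(=O)C(C(=O)O)C(=O)OC(C)(C)C
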